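- Each flask was closed and stirred at constant volume, and I reckoned in fractions of the charge, asking what was left rather than what was made.

| setting | green | red | Wednesday's | Monday's |
|---|---|---|---|---|
| substrate | 0.20 M | 0.20 M | 0.20 M | 0.20 M |
| reagent | 1.3 equiv | 1.4 equiv | 1.00 equiv | 1.20 equiv |
| free catalyst | 0.5 mol% | 0.5 mol% | 0.5 mol% | 0.5 mol% |
| remark | run made earlier | run made earlier |  |  |
| time |  |  | 3.0 min | 3.0 min |

| run | time / min | catalyst intermediate B / % | substrate / % | catalyst intermediate A / % | side product / % | target / % |
|---|---|---|---|---|---|---|
| green | 0.250 | 0.5 | 67.8 | 0.3 | 6.3 | 26.0 |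
| green | 0.333 | 0 | 57.0 | 0 | 11.0 | 32.1 |
| green | 0.500 | 0.6 | 37.1 | 0 | 17.4 | 43.6 |
| green | 0.833 | 0 | 9.1 | 0.7 | 27.5 | 63.0 |
| green | 1.33 | 0.1 | 0.7 | 0 | 28.8 | 70.7 |
| green | 2.00 | 0.2 | 0 | 0.4 | 28.2 | 71.2 |
| green | 3.00 | 0 | 0 | 0.2 | 28.8 | 70.8 |
| red | 0.250 | 0 | 66.1 | 0 | 7.9 | 27.7 |
| red | 0.333 | 0.2 | 54.8 | 0 | 10.8 | 34.9 |
| red | 0.500 | 0 | 34.8 | 0.5 | 18.1 | 46.6 |
| red | 0.833 | 0.4 | 6.4 | 0.3 | 26.7 | 66.2 |
| red | 1.33 | 0 | 0.1 | 0.4 | 27.8 | 71.8 |
| red | 2.00 | 0 | 0.3 | 0.8 | 27.9 | 72.0 |
| red | 3.00 | 0 | 0 | 1.0 | 27.0 | 72.2 |

(readings scatter by 0.5 percentage points)

- percent here means substrate units held: one side product counts as two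
- steps that have been proposed: substrate + free catalyst -> catalyst intermediate A; catalyst intermediate A <-> catalyst intermediate B; reagent + catalyst intermediate B <-> catalyst intermediate C; catalyst intermediate C -> free catalyst + target; substrate + target -> side product

- which of these there is most of at the end, counted by the substrate in it, Wednesday's (catalyst intermediate B / target / side product / catalyst intermediate A / substrate)
- which of these there is most of at the end, counted by the substrate in it, Monday's (catalyst intermediate B / target / side product / catalyst intermediate A / substrate)
- final amount of the leader among these, as a percentage of the substrate charged, in Wednesday's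
- final amount of the leader among these, as a percentage of the substrate charged, in Monday's

- In the proposed steps each target costs one reagent, and a side product keeps the target it took in and adds one substrate. So reagent spent per substrate charged is target plus half of side product. In the green run, where substrate read 0% at 3.00 min, that came to 85.2%, and I called this figure the reagent need.

- The bench rule says that reagent in excess leaves the yield unchanged, and the earlier runs seemed to agree: 1.3 equiv gave 70.8% target and 1.4 equiv gave 72.2%, a gap of 1.4 percentage points against a scatter of 0.5 points. Applied honestly, it promised about the green value in both new flasks.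

- I found its border by dividing the need by the charge and taking the fraction of reagent left. With the green need carried over unchanged as an estimate, that gave 34.5% for green, 29.0% for Monday's and 14.8% for Wednesday's. By this reckoning substrate stayed the limiting reagent, but the proposed side step uses no reagent, so I expected the loss to grow as the fraction left fell.

- I therefore drew a straight line through the red and green targets, remembering that it rests on two readings with their scatter. It gave 69.4% for Monday's and 66.6% for Wednesday's, with target leading in both, and I held the Wednesday figure as too high.

- The forecast also named target as leader in both flasks, but it stood lower on Wednesday's, at 62%, and gave 69% on Monday's. Its ground was: “The rate is therefore first order in reagent and zero order in substrate until substrate runs out.”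

- The flasks gave target as leader, at 64.6% in Wednesday's and 69.4% in Monday's, so the forecast held on both.

    substrate + free catalyst → catalyst intermediate A (k = 438 M⁻¹ s⁻¹)
    catalyst intermediate A ⇌ catalyst intermediate B (K = 3.40, k = 91.7 s⁻¹)
    reagent + catalyst intermediate B ⇌ catalyst intermediate C (K = 39.0 M⁻¹, k = 39.1 M⁻¹ s⁻¹)
    catalyst intermediate C → free catalyst + target (k = 12.7 s⁻¹)
    substrate + target → side product (k = 0.104 M⁻¹ s⁻¹)

- Wednesday's need came to 82.3%, which leaves 17.7% of the reagent, and the flask held 18%. A further flask, like Wednesday's but with 0.3 mol% of free catalyst, reckoned by its own target and side product to 22.6% of the reagent left, and it held 23%. In Wednesday's at 0.455 min, target was made 3.37 times as fast as it was used up. At that moment in Wednesday's, substrate went to catalyst intermediate A 3.4 times as fast as to side product.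

The runs come from a simulation from invented constants.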